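- Count this flask on two clocks read off the earlier runs: a short one for the start, a long one for the charge.

| setting | dusk | midnight | flask |
|---|---|---|---|
| substrate | 0.56 M | 0.88 M | 0.40 M |
| gas | 96 mM (held) | 96 mM (held) | 96 mM (held) |
| remark | run made earlier | run made earlier |  |
| time |  |  | 10 h |

- dusk (time / h: target / %): 1.50: 0.4; 3.00: 3.0; 5.00: 7.2; 6.00: 9.5; 8.00: 14.1
- midnight (time / h: target / %): 0.667: 0; 2.00: 0.1; 4.00: 3.5; 6.00: 7.4; 8.00: 11.6

(standard deviation of a reading: 0.3 percentage points)

- how much target there is at 10 h, in percent of the substrate charged
- concentration of partner in solution at 10 h, in percent of saturation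

- at the start none of the gas is in solution
- partner is what gas becomes in solution

- The first rung was the lag (the induction period), the time at which the late straight line of target meets zero. I read 1.87 h in the dusk run and a longer 2.48 h in the midnight run, so I drew a straight line through the two charges and put the flask at 1.57 h.
- The next rung was the asked 10 h, later than that lag, so I expected the flask to be on its straight line by then.
- The last rung came from the late slopes. The dusk line needed 43.5 h per whole charge and the midnight line 47.6 h; I kept the dusk value, from the charge nearer to the flask, and called it the crossing time.
- It was longer than the asked time, so the flask covered part of one crossing, and time on the line over crossing time gave me 19.4 %.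
- The forecast read 20.3 % of target and 90 % for [partner], holding that “partner climbs quickly to a plateau”. My count lay below its figure, and I set no figure of my own on [partner], which no run read.
- The flask gave 18.7 % of target and 76.8 % for [partner]. My count stood 0.70 percentage points above the target figure, and for the same flask read at 6.0 h, the same lag and crossing time gave 10.2 % against its simulated 11.2 %.

    substrate ⇌ intermediate A (K = 1.30, k = 0.240 h⁻¹)
    substrate + partner → intermediate B (k = 7.10 M⁻¹ h⁻¹)
    substrate → intermediate C (k = 0.0810 h⁻¹)
    intermediate C ⇌ intermediate D (K = 0.540, k = 0.0180 h⁻¹)
    partner + intermediate B → intermediate E (k = 71.0 M⁻¹ h⁻¹)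
    intermediate E ⇌ target (K = 25.0, k = 0.110 h⁻¹)
    gas ⇌ partner, rate k7*(csat - [partner]) (kL = 1.30 h⁻¹)
    partner + target → over-reaction product (k = 1.60 M⁻¹ h⁻¹)

- Intermediate E went forward to target with a half-life of 6.3 h, the way back not counted, so the asked 10 h in this flask was 1.59 such half-lives. At that time this flask held more intermediate E, 31.8 %, than target, 18.7 %.

(The runs were generated by integration with constants of no real substance.)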